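**Plan**

- Retrosynthesis cuts: the six aryl benzyl ethers; the biaryl bond between C5 of one guaiacyl ring of the lignan and C5' of ring B (Suzuki–Miyaura); the C4 carbonyl and C3 hydroxyl, traced back to the C3=C4 alkene of a flav-3-ene; the C4–C4a bond of ring C (alkyne hydroarylation); the O1–C2 aryl ether (Mitsunobu); the C2–C3 bond (aldehyde alkynylation).
- Forward order: ring B aldehyde → propargylic alcohol → aryl propargyl ether → ring C closed onto ring A → syn-dihydroxylation → union with the boronate made from (+)-pinoresinol → oxidation at C4 → global debenzylation.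
- Enabling feature: ring A enters as a 3,5-bis(benzyloxy)phenyl ether. Its two ortho C–H carbons are equivalent, and each is ortho, ortho and para to O1, O5 and O7. Tethered through O1–C2–C3, the alkyne terminus (future C4) can reach only this carbon (future C4a), so the unfunctionalised arene closes ring C under monovalent-gold π-acid catalysis.
- Stereochemistry: C2 comes from a catalytic enantioselective alkynylation followed by Mitsunobu inversion. C3 comes from osmylation anti to the C2 aryl group (the C4 carbinol centre is oxidised away). The four lignan stereocentres are carried in from (+)-pinoresinol.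

Key step: step 4

Assumption: (R,R)-ProPhenol is taken to give the carbinol configuration drawn for 4 and 5; if a test reaction shows the opposite facial sense, (S,S)-ProPhenol is used and nothing else changes.

**Step 1**
Reactants: 1 3-bromo-4,5-dihydroxybenzaldehyde
Product: 2 3,4-bis(benzyloxy)-5-bromobenzaldehyde
Conditions: BnBr (2.4 equiv), K2CO3, DMF, 50 °C
Reagents that add atoms: benzyl bromide BrCc1ccccc1
Why: Williamson etherification of both catechol hydroxyls gives benzyl ethers that should withstand every later step and leave together at the end.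

**Step 2**
Reactants: 2 3,4-bis(benzyloxy)-5-bromobenzaldehyde; 3 ethynyltrimethylsilane
Product: 5 (1R)-1-[3,4-bis(benzyloxy)-5-bromophenyl]prop-2-yn-1-ol, via silylated propargylic alcohol 4 (not isolated)
Conditions: Me2Zn, (R,R)-ProPhenol (10 mol %), Ph3PO (20 mol %), toluene, 4 °C; aqueous work-up; then K2CO3, MeOH, rt
Reagents that add atoms: none
Why: Zinc–ProPhenol-catalysed enantioselective alkynylation of the aryl aldehyde, in which the chiral dinuclear zinc pocket delivers the zinc acetylide to one carbonyl face and so sets the carbinol stereocentre (later C2), followed by carbonate methanolysis of the C–Si bond on the crude product.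

**Step 3**
Reactants: 5 (1R)-1-[3,4-bis(benzyloxy)-5-bromophenyl]prop-2-yn-1-ol; 6 3,5-bis(benzyloxy)phenol
Product: 7 1,2-bis(benzyloxy)-5-[(1S)-1-[3,5-bis(benzyloxy)phenoxy]prop-2-yn-1-yl]-3-bromobenzene
Conditions: PPh3, DIAD, toluene, 0 °C to rt
Reagents that add atoms: none
Why: Mitsunobu etherification, in which the phenol displaces the oxyphosphonium group by SN2 with inversion so that (R)-5 should give (S)-7, the meta bromine and meta benzyloxy groups of ring B offsetting the para oxygen enough that ionisation should not compete in toluene at low temperature.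

**Step 4**
Reactants: 7 1,2-bis(benzyloxy)-5-[(1S)-1-[3,5-bis(benzyloxy)phenoxy]prop-2-yn-1-yl]-3-bromobenzene
Product: 8 (2S)-5,7-bis(benzyloxy)-2-[3,4-bis(benzyloxy)-5-bromophenyl]-2H-chromene
Conditions: Ph3PAuNTf2 (3 mol %), CH2Cl2, 0 °C to rt; filtration through basic alumina; used at once
Reagents that add atoms: none
Why: The cationic monovalent gold complex Ph3PAuNTf2 binds the terminal alkyne of 7 as a π-acid, the ring A carbon ortho to the ether oxygen (future C4a) attacks the alkyne terminus (future C4) anti to gold, and rearomatisation followed by protodeauration of the C3 vinylgold releases 8 and the catalyst. The closest known reaction type is the gold-catalysed cycloisomerisation (intramolecular hydroarylation) of aryl propargyl ethers to 2H-chromenes, a Friedel–Crafts-type C–H alkenylation that needs no halide or metal on ring A. Ring C is closed in the 6-endo-dig mode, the 5-exo-dig alternative being disfavoured because it would build positive charge on C3 next to the electron-withdrawing C2–O bond and end in a strained exocyclic alkene. No stereocentre is formed, and C2 should keep its configuration because the O1–C2 bond is not broken on this pathway; the weakly Lewis acidic catalyst, the low temperature and the basic alumina filtration are chosen to keep that benzylic propargylic ether from ionising. The step needs site selectivity on ring A and chemoselectivity for ring A over ring B: the two ortho C–H carbons of the 3,5-bis(benzyloxy)phenyl ether are equivalent by rotation about the O–aryl bond and each is ortho, ortho and para to three oxygen substituents, whereas the brominated ring B is less nucleophilic and could reach the alkyne only by a 5-endo closure.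

**Step 5**
Reactants: 8 (2S)-5,7-bis(benzyloxy)-2-[3,4-bis(benzyloxy)-5-bromophenyl]-2H-chromene
Product: 9 (2R,3S,4S)-5,7-bis(benzyloxy)-2-[3,4-bis(benzyloxy)-5-bromophenyl]chromane-3,4-diol
Conditions: OsO4 (2 mol %), NMO, acetone/H2O, 0 °C to rt
Reagents that add atoms: osmium tetroxide O=[Os](=O)(=O)=O; N-methylmorpholine N-oxide C[N+]1([O-])CCOCC1; water O
Why: Upjohn dihydroxylation, a suprafacial syn addition that should take place on the face of the C3=C4 alkene opposite to the C2 aryl group and so set C3 (and C4) in the 2,3-trans-3,4-cis arrangement.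

**Step 6**
Reactants: 10 (+)-pinoresinol
Product: 11 4-[(1S,3aR,4S,6aR)-4-(4-hydroxy-3-methoxyphenyl)tetrahydro-1H,3H-furo[3,4-c]furan-1-yl]-2-iodo-6-methoxyphenol (5-iodopinoresinol)
Conditions: I2 (0.5 equiv), NaHCO3, THF/H2O, 0 °C; recovered 10 recycled
Reagents that add atoms: iodine [I][I]
Why: Electrophilic iodination of the phenolate goes ortho to the free hydroxyl because the para position is blocked, and since the two guaiacyl rings react independently half an equivalent of iodine is used so that mainly the mono-iodide should form beside recoverable 10.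

**Step 7**
Reactants: 11 5-iodopinoresinol
Product: 12 (1S,3aR,4S,6aR)-1-[4-(benzyloxy)-3-iodo-5-methoxyphenyl]-4-[4-(benzyloxy)-3-methoxyphenyl]tetrahydro-1H,3H-furo[3,4-c]furan
Conditions: BnBr, K2CO3, DMF, 50 °C
Reagents that add atoms: benzyl bromide BrCc1ccccc1
Why: Williamson etherification of both phenols, the iodine-flanked one included, matches the protecting groups of the flavonoid half.

**Step 8**
Reactants: 12 the di-O-benzyl iodide
Product: 13 2-{2-(benzyloxy)-5-[(1S,3aR,4S,6aR)-4-[4-(benzyloxy)-3-methoxyphenyl]tetrahydro-1H,3H-furo[3,4-c]furan-1-yl]-3-methoxyphenyl}-4,4,5,5-tetramethyl-1,3,2-dioxaborolane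
Conditions: B2pin2, Pd(dppf)Cl2 (5 mol %), KOAc, 1,4-dioxane, 85 °C
Reagents that add atoms: bis(pinacolato)diboron CC1(C)OB(OC1(C)C)B1OC(C)(C)C(C)(C)O1
Why: Miyaura borylation of the aryl iodide under zerovalent-palladium catalysis with KOAc as a mild base should leave the benzylic ethers of the furofuran untouched.

**Step 9**
Reactants: 9 the bromo diol; 13 the lignan boronate
Product: 14 (2R,3S,4S)-5,7-bis(benzyloxy)-2-{3,4-bis(benzyloxy)-5-[2-(benzyloxy)-5-[(1S,3aR,4S,6aR)-4-[4-(benzyloxy)-3-methoxyphenyl]tetrahydro-1H,3H-furo[3,4-c]furan-1-yl]-3-methoxyphenyl]phenyl}chromane-3,4-diol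
Conditions: Pd(OAc)2 (5 mol %), SPhos (10 mol %), K3PO4, 1,4-dioxane/H2O, 70 °C
Reagents that add atoms: none
Why: Suzuki–Miyaura coupling with the Pd(OAc)2/SPhos system, chosen because both partners are electron-rich and carry an ortho benzyloxy group, is run at the base-stable diol stage so that the base-sensitive ketol is never exposed to phosphate.

**Step 10**
Reactants: 14 the coupled diol
Product: 15 (2R,3R)-5,7-bis(benzyloxy)-2-{3,4-bis(benzyloxy)-5-[2-(benzyloxy)-5-[(1S,3aR,4S,6aR)-4-[4-(benzyloxy)-3-methoxyphenyl]tetrahydro-1H,3H-furo[3,4-c]furan-1-yl]-3-methoxyphenyl]phenyl}-3-hydroxychroman-4-one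
Conditions: activated MnO2 (excess), CH2Cl2, rt
Reagents that add atoms: none
Why: Chemoselective benzylic alcohol oxidation by activated MnO2 should convert only the C4 carbinol next to the trioxygenated ring A and leave the aliphatic C3 hydroxyl, whose configuration is retained and is in any case the thermodynamically preferred 2,3-trans one.

**Step 11**
Reactants: 15 the hexa-O-benzyl ketol
Product: 16 (2R,3R)-2-{3,4-dihydroxy-5-[2-hydroxy-5-[(1S,3aR,4S,6aR)-4-(4-hydroxy-3-methoxyphenyl)tetrahydro-1H,3H-furo[3,4-c]furan-1-yl]-3-methoxyphenyl]phenyl}-3,5,7-trihydroxychroman-4-one (CNP0226398.1)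
Conditions: H2 (1 atm), 10% Pd/C, EtOAc/MeOH, rt, stopped at full debenzylation
Reagents that add atoms: none
Why: Hydrogenolysis of the six aryl benzyl ethers over Pd/C under neutral conditions should be complete well before the dialkyl benzylic C–O bonds of the furofuran and of ring C are attacked.

**Compound list**

1 | 3-bromo-4,5-dihydroxybenzaldehyde | O=Cc1cc(O)c(O)c(Br)c1 | starting material
2 | 3,4-bis(benzyloxy)-5-bromobenzaldehyde | O=Cc1cc(Br)c(OCc2ccccc2)c(OCc2ccccc2)c1 | intermediate
3 | ethynyltrimethylsilane | C#C[Si](C)(C)C | starting material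
4 | (1S)-1-[3,4-bis(benzyloxy)-5-bromophenyl]-3-(trimethylsilyl)prop-2-yn-1-ol | C[Si](C)(C)C#C[C@@H](O)c1cc(Br)c(OCc2ccccc2)c(OCc2ccccc2)c1 | intermediate (not isolated)
5 | (1R)-1-[3,4-bis(benzyloxy)-5-bromophenyl]prop-2-yn-1-ol | C#C[C@@H](O)c1cc(Br)c(OCc2ccccc2)c(OCc2ccccc2)c1 | intermediate
6 | 3,5-bis(benzyloxy)phenol | Oc1cc(OCc2ccccc2)cc(OCc2ccccc2)c1 | starting material
7 | 1,2-bis(benzyloxy)-5-[(1S)-1-[3,5-bis(benzyloxy)phenoxy]prop-2-yn-1-yl]-3-bromobenzene | C#C[C@H](Oc1cc(OCc2ccccc2)cc(OCc2ccccc2)c1)c1cc(Br)c(OCc2ccccc2)c(OCc2ccccc2)c1 | intermediate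
8 | (2S)-5,7-bis(benzyloxy)-2-[3,4-bis(benzyloxy)-5-bromophenyl]-2H-chromene | Brc1cc([C@H]2Oc3cc(OCc4ccccc4)cc(OCc4ccccc4)c3C=C2)cc(OCc2ccccc2)c1OCc1ccccc1 | intermediate
9 | (2R,3S,4S)-5,7-bis(benzyloxy)-2-[3,4-bis(benzyloxy)-5-bromophenyl]chromane-3,4-diol | Brc1cc([C@H]2Oc3cc(OCc4ccccc4)cc(OCc4ccccc4)c3[C@H](O)[C@@H]2O)cc(OCc2ccccc2)c1OCc1ccccc1 | intermediate
10 | (+)-pinoresinol, 4,4'-[(1S,3aR,4S,6aR)-tetrahydro-1H,3H-furo[3,4-c]furan-1,4-diyl]bis(2-methoxyphenol) | COc1cc([C@H]2OC[C@H]3[C@@H]2CO[C@@H]3c2ccc(O)c(OC)c2)ccc1O | starting material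
11 | 5-iodopinoresinol | COc1cc([C@H]2OC[C@H]3[C@@H]2CO[C@@H]3c2cc(OC)c(O)c(I)c2)ccc1O | intermediate
12 | di-O-benzyl-5-iodopinoresinol | COc1cc([C@H]2OC[C@H]3[C@@H]2CO[C@@H]3c2cc(OC)c(OCc4ccccc4)c(I)c2)ccc1OCc1ccccc1 | intermediate
13 | di-O-benzylpinoresinol 5-pinacolboronate | COc1cc([C@H]2OC[C@H]3[C@@H]2CO[C@@H]3c2cc(OC)c(OCc4ccccc4)c(B4OC(C)(C)C(C)(C)O4)c2)ccc1OCc1ccccc1 | intermediate
14 | hexa-O-benzyl biaryl (2R,3S,4S)-flavan-3,4-diol | COc1cc([C@H]2OC[C@H]3[C@@H]2CO[C@@H]3c2cc(OC)c(OCc4ccccc4)c(-c4cc([C@H]5Oc6cc(OCc7ccccc7)cc(OCc7ccccc7)c6[C@H](O)[C@@H]5O)cc(OCc5ccccc5)c4OCc4ccccc4)c2)ccc1OCc1ccccc1 | intermediate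
15 | hexa-O-benzyl ether of the target, (2R,3R)-ketol | COc1cc([C@H]2OC[C@H]3[C@@H]2CO[C@@H]3c2cc(OC)c(OCc4ccccc4)c(-c4cc([C@H]5Oc6cc(OCc7ccccc7)cc(OCc7ccccc7)c6C(=O)[C@@H]5O)cc(OCc5ccccc5)c4OCc4ccccc4)c2)ccc1OCc1ccccc1 | intermediate
16 | CNP0226398.1 | COc1cc([C@H]2OC[C@H]3[C@@H]2CO[C@@H]3c2cc(OC)c(O)c(-c3cc([C@H]4Oc5cc(O)cc(O)c5C(=O)[C@@H]4O)cc(O)c3O)c2)ccc1O | target

**Totals**

Total step count: 11. Longest linear sequence: 8 steps (steps 1, 2, 3, 4, 5, 9, 10, 11).

**Steps most likely to fail**

Step 4. The cationic gold catalyst or adventitious acid may ionise the doubly activated O1–C2 bond of 7 or of 8, which would erode the configuration at C2 or move the propargyl group from oxygen to carbon. The fallback sets out from 7 and closes the same C4–C4a bond at the aldehyde oxidation level. Ruthenium-catalysed anti-Markovnikov hydration of the terminal alkyne (CpRu(MeCN)3PF6 with 5,5'-bis(trifluoromethyl)-2,2'-bipyridine, acetone/H2O) should give (3S)-3-[3,4-bis(benzyloxy)-5-bromophenyl]-3-[3,5-bis(benzyloxy)phenoxy]propanal F1. Intramolecular Friedel–Crafts hydroxyalkylation of the same ring A carbon onto the aldehyde (catalytic Sc(OTf)3, CH2Cl2, −20 °C) should give (2S)-5,7-bis(benzyloxy)-2-[3,4-bis(benzyloxy)-5-bromophenyl]chroman-4-ol F2 as a mixture of C4 epimers. Mild dehydration (catalytic PPTS, 4 Å molecular sieves, toluene) comes back to the route at 8.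

Step 3. Partial ionisation of the benzylic propargylic oxyphosphonium intermediate, or SN2' attack at the alkyne terminus, would lower the enantiopurity at C2 or divert material to an allenyl ether. The fallback sets out from 5. Acetylation (Ac2O, pyridine) gives (1R)-1-[3,4-bis(benzyloxy)-5-bromophenyl]prop-2-yn-1-yl acetate F3. A copper–pybox-catalysed enantioconvergent propargylic etherification with phenol 6 (CuOTf·0.5C6H6, chiral Ph-pybox, iPr2NEt, low temperature) then passes through a copper allenylidene, which erases the carbinol centre and lets the ligand set C2. This comes back to the route at 7.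

Step 11. Over-reduction may occur: hydrogenolytic opening of the benzylic C–O bonds of the furofuran (and of O1–C2) could compete with removal of the last benzyl ethers. The fallback sets out from 15 and replaces hydrogenolysis by Lewis acid debenzylation with a cation scavenger (BCl3, pentamethylbenzene, CH2Cl2, −78 °C). It arrives directly at 16, so no new compound arises (F0).

**Further compounds**

F1 | step 4 | (3S)-3-[3,4-bis(benzyloxy)-5-bromophenyl]-3-[3,5-bis(benzyloxy)phenoxy]propanal | O=CC[C@H](Oc1cc(OCc2ccccc2)cc(OCc2ccccc2)c1)c1cc(Br)c(OCc2ccccc2)c(OCc2ccccc2)c1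
F2 | step 4 | (2S)-5,7-bis(benzyloxy)-2-[3,4-bis(benzyloxy)-5-bromophenyl]chroman-4-ol (both C4 epimers) | Brc1cc([C@H]2Oc3cc(OCc4ccccc4)cc(OCc4ccccc4)c3C(O)C2)cc(OCc2ccccc2)c1OCc1ccccc1
F3 | step 3 | (1R)-1-[3,4-bis(benzyloxy)-5-bromophenyl]prop-2-yn-1-yl acetate | C#C[C@@H](OC(C)=O)c1cc(Br)c(OCc2ccccc2)c(OCc2ccccc2)c1
F0 | step 11 | none | none
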